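**Strategy.** The route rests on cutting the C2–C3 bond of ring C. C3 is the alpha carbon of the C4 ketone, and C2 is benzylic and bonded to O1, so in an O1 benzyl ether its C–H bonds are the most hydridic in the molecule. A chiral dirhodium carboxylate turns a terminal diazoketone into a carbene at C3 that inserts into one of the two enantiotopic OCH2Ph hydrogens. This single operation forms C2–C3, closes ring C and sets C2 as S. The precursor is a pentasubstituted 2-diazoacetophenone carrying OBn at the future O1, a bulky silyl ether at the future O5, the geranyl chain and the methoxy group.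

Key step: step 5

**Remarks on the chemistry.**
- Geranyl = (2E)-3,7-dimethylocta-2,6-dien-1-yl throughout.
- O5 is protected as the triisopropylsilyl (TIPS) ether rather than a smaller silyl ether. It should resist migration to the lithium enolate and hydrolysis during diazo transfer, it screens O5 from the carbene, and it still leaves with buffered fluoride.
- The enantiomer of Rh2(PTTL)4, dirhodium tetrakis[N-phthaloyl-tert-leucinate], that gives the (2S) product is used in step 5. The first run will show the sense of induction.

**Route**

Step 1
Reactants: 1 2',6'-dihydroxy-4'-methoxyacetophenone; 2 geranyl bromide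
Product: 3 1-[3-geranyl-2,6-dihydroxy-4-methoxyphenyl]ethanone
Conditions: 2 (0.9 equiv), 10% aq KOH, 0 °C to rt
Reagents that add atoms: geranyl bromide (2), CC(C)=CCC/C(C)=C/CBr
Why: C-allylation of an ambident phenoxide (Friedel–Crafts-type alkylation at ring carbon): in water the phenoxide oxygens are hydrogen-bonded, so the primary allylic bromide should be attacked by C3', which is equivalent to C5' by symmetry, and direct SN2 displacement keeps the E alkene; O-geranyl and bis-geranyl by-products are expected and are removed by chromatography.

Step 2
Reactants: 3 1-[3-geranyl-2,6-dihydroxy-4-methoxyphenyl]ethanone; 4 benzyl bromide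
Product: 5 1-[6-(benzyloxy)-3-geranyl-2-hydroxy-4-methoxyphenyl]ethanone
Conditions: BnBr (1.05 equiv), K2CO3, acetone, 50 °C
Reagents that add atoms: benzyl bromide (4), BrCc1ccccc1
Why: Williamson ether synthesis under carbonate conditions: the hydroxyl between the acetyl and geranyl groups is the more shielded and keeps the hydrogen bond to the carbonyl, so the open hydroxyl should be benzylated, and the remaining chelated phenol resists a second alkylation.

Step 3
Reactants: 5 1-[6-(benzyloxy)-3-geranyl-2-hydroxy-4-methoxyphenyl]ethanone
Product: 6 1-[6-(benzyloxy)-3-geranyl-4-methoxy-2-(triisopropylsilyloxy)phenyl]ethanone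
Conditions: TIPSOTf, 2,6-lutidine, CH2Cl2, 0 °C to rt
Reagents that add atoms: triisopropylsilyl trifluoromethanesulfonate, CC(C)[Si](C(C)C)(C(C)C)OS(=O)(=O)C(F)(F)F
Why: Silylation of a hindered, hydrogen-bonded phenol with a silyl triflate and a pyridine base; the triflate is electrophilic enough for the crowded oxygen, 2,6-lutidine is too weak to drive enol silylation of the acetyl group at this temperature, and the alkenes are inert under these buffered conditions.

Step 4
Reactants: 6 1-[6-(benzyloxy)-3-geranyl-4-methoxy-2-(triisopropylsilyloxy)phenyl]ethanone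
Product: 8 1-[6-(benzyloxy)-3-geranyl-4-methoxy-2-(triisopropylsilyloxy)phenyl]-2-diazoethanone, via trifluoroacetyl diketone 7 (not isolated)
Conditions: LiN(SiMe3)2, THF, −78 °C; CF3CO2CH2CF3, −78 °C; aq NH4Cl; then p-ABSA, Et3N, H2O (1 equiv), MeCN, rt
Reagents that add atoms: 2,2,2-trifluoroethyl trifluoroacetate, O=C(OCC(F)(F)F)C(F)(F)F (the COCF3 group of 7 only); 4-acetamidobenzenesulfonyl azide (p-ABSA), CC(=O)Nc1ccc(cc1)S(=O)(=O)N=[N+]=[N-] (the N2 unit of 8)
Why: Detrifluoroacetylative Regitz diazo transfer: the methyl group is the only enolisable position, its lithium enolate undergoes Claisen acylation by the trifluoroacetate at −78 °C (cold enough that the bulky silyl group should not migrate), and the activated diketone 7, taken on crude, accepts the diazo group from the sulfonyl azide while the trifluoroacetyl group leaves as the N-acylsulfonamide.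

Step 5
Reactants: 8 1-[6-(benzyloxy)-3-geranyl-4-methoxy-2-(triisopropylsilyloxy)phenyl]-2-diazoethanone
Product: 9 (2S)-6-geranyl-7-methoxy-2-phenyl-5-(triisopropylsilyloxy)chroman-4-one
Conditions: Rh2(PTTL)4 (2 mol %; catalyst enantiomer chosen for 2S), 4 Å MS, CH2Cl2, 0 °C, slow addition of 8
Reagents that add atoms: none
Why: The dirhodium tetracarboxylate (divalent rhodium) expels nitrogen from the diazoketone to give an electrophilic rhodium carbene at C3, which inserts into a benzylic C–H of the O1–CH2Ph group through a concerted, asynchronous three-centre transition state with hydride-like transfer, releasing the catalyst. The closest known reaction type is the chiral dirhodium carboxylate catalysed intramolecular C–H insertion of ortho-alkoxyaryl diazoketones next to the ether oxygen, which gives chroman-4-ones. Ring C closes as a six-membered ring by 1,6-insertion (carbene carbon counted as 1, the benzylic carbon as 6), the only activated C–H bond within reach. C2 is the only new stereocentre and is set by catalyst control: the phthalimido walls of the four tert-leucinate ligands differentiate the two enantiotopic benzylic hydrogens, the substrate having no stereocentre of its own. The step needs insertion to beat attack of the carbene on O1 (oxonium ylide, then 1,2-benzyl Stevens shift to a 2-benzylbenzofuran-3-one); this should be secured by the double activation of the C–H bond by O1 and phenyl, by the low nucleophilicity of an aryl ether oxygen conjugated to the acyl-bearing ring, and by the carboxylate ligand set. O5 is screened by the triisopropylsilyl group and offers no activated C–H, the geranyl alkenes sit meta to the acyl group and cannot reach the carbene, and slow addition under dilution suppresses carbene dimerisation.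

Step 6
Reactants: 9 (2S)-6-geranyl-7-methoxy-2-phenyl-5-(triisopropylsilyloxy)chroman-4-one
Product: 10 (2S)-6-geranylpinostrobin, (2S)-6-geranyl-5-hydroxy-7-methoxy-2-phenylchroman-4-one
Conditions: Bu4NF, AcOH (1:1), THF, 0 °C
Reagents that add atoms: none
Why: Fluoride-induced cleavage of an aryl silyl ether; acetic acid protonates the phenoxide as it forms, so ring C should not open by retro-oxa-Michael (E1cB) reaction and C2 keeps its configuration, while the ketone, the geranyl chain and the methyl ether are inert.

**Compound list**

1 | 2',6'-dihydroxy-4'-methoxyacetophenone | CC(=O)c1c(O)cc(OC)cc1O | starting material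
2 | geranyl bromide, (2E)-1-bromo-3,7-dimethylocta-2,6-diene | CC(C)=CCC/C(C)=C/CBr | starting material
3 | 1-[3-geranyl-2,6-dihydroxy-4-methoxyphenyl]ethanone | CC(=O)c1c(O)cc(OC)c(C/C=C(\C)CCC=C(C)C)c1O | intermediate
4 | benzyl bromide | BrCc1ccccc1 | starting material
5 | 1-[6-(benzyloxy)-3-geranyl-2-hydroxy-4-methoxyphenyl]ethanone | CC(=O)c1c(OCc2ccccc2)cc(OC)c(C/C=C(\C)CCC=C(C)C)c1O | intermediate
6 | 1-[6-(benzyloxy)-3-geranyl-4-methoxy-2-(triisopropylsilyloxy)phenyl]ethanone | CC(=O)c1c(OCc2ccccc2)cc(OC)c(C/C=C(\C)CCC=C(C)C)c1O[Si](C(C)C)(C(C)C)C(C)C | intermediate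
7 | 1-[6-(benzyloxy)-3-geranyl-4-methoxy-2-(triisopropylsilyloxy)phenyl]-4,4,4-trifluorobutane-1,3-dione | FC(F)(F)C(=O)CC(=O)c1c(OCc2ccccc2)cc(OC)c(C/C=C(\C)CCC=C(C)C)c1O[Si](C(C)C)(C(C)C)C(C)C | intermediate
8 | 1-[6-(benzyloxy)-3-geranyl-4-methoxy-2-(triisopropylsilyloxy)phenyl]-2-diazoethanone | [N-]=[N+]=CC(=O)c1c(OCc2ccccc2)cc(OC)c(C/C=C(\C)CCC=C(C)C)c1O[Si](C(C)C)(C(C)C)C(C)C | intermediate
9 | (2S)-6-geranyl-7-methoxy-2-phenyl-5-(triisopropylsilyloxy)chroman-4-one | COc1cc2c(c(O[Si](C(C)C)(C(C)C)C(C)C)c1C/C=C(\C)CCC=C(C)C)C(=O)C[C@@H](c1ccccc1)O2 | intermediate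
10 | (2S)-6-geranylpinostrobin, (2S)-6-geranyl-5-hydroxy-7-methoxy-2-phenylchroman-4-one | COc1cc2c(c(O)c1C/C=C(\C)CCC=C(C)C)C(=O)C[C@@H](c1ccccc1)O2 | target

**Totals.** Total step count: 6. Longest linear sequence: 6 steps (from 1).

**Steps most likely to fail**

1. Step 5. Capture of the carbene by the O1 lone pair (ylide formation followed by benzyl migration to a five-membered ring) may outrun insertion, or the catalyst may distinguish the two enantiotopic benzylic hydrogens only weakly. The fallback makes the C2–phenyl bond by asymmetric conjugate addition and uses no carbene; it sets out from 3 and returns at 9. Allyl bromide and K2CO3 in acetone should alkylate the open hydroxyl of 3 to give the allyl ether F1. TIPSOTf and 2,6-lutidine then give the allyl silyl bis-ether F2. Pd(PPh3)4 (zerovalent palladium) with morpholine in THF removes the allyl group and leaves the phenol F3, free at the future O1 and blocked at O5. Heating with N,N-dimethylformamide dimethyl acetal gives the enaminone F4, which closes on silica gel or with pyridinium p-toluenesulfonate, losing dimethylamine, to the chromone F5. Conjugate addition of phenylboronic acid under Pd(OCOCF3)2 and the t-BuPyOx enantiomer that leads to 2S (NH4PF6, water, 1,2-dichloroethane, 60 °C) then gives 9 without base.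

2. Step 4. Transfer of the silyl group from O5 to the neighbouring enolate oxygen, or its hydrolysis in the aqueous amine stage, would free a phenoxide that condenses with the trifluoroacetyl ketone to a 2-trifluoromethylchromone; acylation of the crowded enolate may also stall. The fallback uses no enolate and no strong base; it sets out from 6 and returns at 8. Heating 6 with N,N-dimethylformamide dimethyl acetal in toluene gives the enaminone F6. Tosyl azide in acetonitrile at room temperature adds across the enamine double bond, and the triazoline fragments to 8 and the N-sulfonylformamidine.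

3. Step 1. Alkylation at oxygen rather than carbon, and a second alkylation at the other ring position, would drain material. The fallback is O-alkylation followed by rearrangement; it sets out from 1 and 2 and returns at 3. K2CO3 in acetone gives the mono-O-geranyl ether F7, the second hydroxyl staying chelated. Montmorillonite K10 in CH2Cl2 at 0 °C then promotes the 1,3-shift of the geranyl group from oxygen to ring carbon, kept cold to avoid chroman formation. Migration to either open ring position gives the same compound 3, since the two positions become equivalent once the phenol is freed.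

**Further compounds**

F1 | step 5 | 1-[6-(allyloxy)-3-geranyl-2-hydroxy-4-methoxyphenyl]ethanone | CC(=O)c1c(OCC=C)cc(OC)c(C/C=C(\C)CCC=C(C)C)c1O
F2 | step 5 | 1-[6-(allyloxy)-3-geranyl-4-methoxy-2-(triisopropylsilyloxy)phenyl]ethanone | CC(=O)c1c(OCC=C)cc(OC)c(C/C=C(\C)CCC=C(C)C)c1O[Si](C(C)C)(C(C)C)C(C)C
F3 | step 5 | 1-[3-geranyl-6-hydroxy-4-methoxy-2-(triisopropylsilyloxy)phenyl]ethanone | CC(=O)c1c(O)cc(OC)c(C/C=C(\C)CCC=C(C)C)c1O[Si](C(C)C)(C(C)C)C(C)C
F4 | step 5 | (E)-3-(dimethylamino)-1-[3-geranyl-6-hydroxy-4-methoxy-2-(triisopropylsilyloxy)phenyl]prop-2-en-1-one | CN(C)/C=C/C(=O)c1c(O)cc(OC)c(C/C=C(\C)CCC=C(C)C)c1O[Si](C(C)C)(C(C)C)C(C)C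
F5 | step 5 | 6-geranyl-7-methoxy-5-(triisopropylsilyloxy)-4H-chromen-4-one | COc1cc2occc(=O)c2c(O[Si](C(C)C)(C(C)C)C(C)C)c1C/C=C(\C)CCC=C(C)C
F6 | step 4 | (E)-1-[6-(benzyloxy)-3-geranyl-4-methoxy-2-(triisopropylsilyloxy)phenyl]-3-(dimethylamino)prop-2-en-1-one | CN(C)/C=C/C(=O)c1c(OCc2ccccc2)cc(OC)c(C/C=C(\C)CCC=C(C)C)c1O[Si](C(C)C)(C(C)C)C(C)C
F7 | step 1 | 1-[2-(geranyloxy)-6-hydroxy-4-methoxyphenyl]ethanone | CC(=O)c1c(O)cc(OC)cc1OC/C=C(\C)CCC=C(C)C
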